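**Retrosynthetic overview**

1. The dihydropyran ring, the spiro centre and the CH(iPr) centre come from one inverse-demand hetero-Diels–Alder reaction of the exocyclic C2=C10 alkene of (1R,5R)-(+)-β-pinene with isobutylidenesyncarpic acid, itself formed by Knoevenagel condensation of syncarpic acid with isobutyraldehyde.
2. The tetramethylcyclohexanetrione ring is not assembled as a six-membered ring. In the same flask it grows out of the four-membered ring of the aldol adduct of 2,2,4,4-tetramethylcyclobutane-1,3-dione (dimethylketene dimer) and ethyl acetate, by retro-aldol ring opening and Dieckmann re-closure (two-carbon ring expansion, 4 → 6).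
3. Enabling feature (chromene numbering of the target): the contiguous ring atoms C5'(=O)–C6'Me2–C7'(=O)–C8'Me2 are the intact ring of the dimer, and the two atoms shared with the pyran ring, C4a' and C8a', are the CH2 and C=O of acetate. In the adduct the carbinol carbon (future C5') is held to C8' by a strained bond β to the ring ketone, so its alkoxide opens that bond and releases a C8' enolate placed for six-ring closure onto the ester carbon (future C8a'). C4a' is then the only enolisable carbon and is the one that condenses with the aldehyde.
4. Ring order: cyclobutane (purchased) → cyclohexanetrione (ring expansion) → dihydropyran (cycloaddition); the pinane bicycle is purchased.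

Key step: step 2

Assumption: the stereodescriptors of the target correspond to the (1R,5R)-(+) enantiomer of β-pinene, not the more common (1S,5S)-(−) form; the (+) enantiomer is taken to be commercially available in high enantiomeric purity.

**Step 1**
Reactants: 1 2,2,4,4-tetramethylcyclobutane-1,3-dione; 2 ethyl acetate
Product: 4 ethyl 2-(1-hydroxy-2,2,4,4-tetramethyl-3-oxocyclobutyl)acetate, via lithium enolate of ethyl acetate 3 (not isolated)
Conditions: LiN(iPr)2 (1.0 equiv), THF, −78 °C; 1 (1.2 equiv), −78 °C; AcOH, −78 °C → rt
Reagents that add atoms: none
Why: Aldol addition of a preformed lithium ester enolate to a non-enolisable, angle-strained and therefore highly electrophilic ketone; at −78 °C with a slight excess of the dione the lithium alkoxide should survive until the cold acetic acid quench and a second addition should be suppressed, and no stereocentre arises because the carbinol carbon lies on the mirror plane of the ring.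

**Step 2**
Reactants: 4 ethyl 2-(1-hydroxy-2,2,4,4-tetramethyl-3-oxocyclobutyl)acetate; 5 isobutyraldehyde (2-methylpropanal); 6 (1R,5R)-(+)-β-pinene
Product: 10 (1S,2S,4'S,5R)-6,6,6',6',8',8'-hexamethyl-4'-(propan-2-yl)-3',4'-dihydrospiro[bicyclo[3.1.1]heptane-2,2'-chromene]-5',7'(6'H,8'H)-dione (target), via ethyl 4,4,6-trimethyl-3,5-dioxoheptanoate 7 (not isolated), via syncarpic acid 8 (not isolated), via isobutylidenesyncarpic acid 9 (not isolated)
Conditions: KOtBu (2.5 equiv), THF, 0 °C → reflux; then, same flask, AcOH (5 equiv), 5 (1.5 equiv), 6 (3 equiv), piperidine (20 mol %), 60 °C
Reagents that add atoms: none
Why: Proposed new method: KOtBu converts 4 into its alkoxide, whose strained ring bond between the carbinol carbon and one CMe2 carbon breaks in a retro-aldol sense (known for 3-hydroxy-2,2,4,4-tetramethylcyclobutanones) to give the enolate of 7, and under the excess base the isopropyl-ketone enolate then attacks the ester carbonyl in a 6-exo-trig Dieckmann closure with loss of ethoxide, so that the two acetate carbons end up inserted into the former four-membered ring (4 → 6), driven by ring strain and by formation of the β-triketone enolate of 8; the closest known reaction types are the ester-anion chemistry by which alkoxide-opened dimethylketene dimer closes to cyclohexane-1,3,5-triones and the Dieckmann closure of 3,5-dioxo esters. After buffering with AcOH, the only enolisable carbon of 8 (between two carbonyls) undergoes piperidinium-acetate-mediated Knoevenagel condensation with 5 to give the 1-oxadiene 9. 9 is trapped by the exocyclic alkene of 6 in an inverse-electron-demand hetero-Diels–Alder reaction, a [4+2] closure of the dihydropyran ring in which the alkene CH2 bonds to the alkylidene carbon and ring carbon C2 to the enone oxygen, the regiochemistry following from the polarity of the 1,1-disubstituted alkene and of the oxadiene. The spiro centre is controlled by the gem-dimethyl bridge of 6, which shields one face so that the C–O bond forms on the face of the methylene bridge; the CH(iPr) centre is controlled by the orientation of the alkene under the symmetric oxadiene, with the small C3 methylene endo beneath the enone flanked by the C8' gem-dimethyl group, the bulky bridgehead C1 exo, and the isopropyl group on the outside of the heterodiene. The step therefore needs facial and exo/endo selectivity, both secured by the bridged bicycle of 6, and preference for cycloaddition over ene transfer of the allylic C3 hydrogen, which the strongly polarised s-cis-locked oxadiene should favour; the epimer at the isopropyl-bearing carbon is the expected minor product and is to be removed by chromatography.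

**Compound list**

1 | 2,2,4,4-tetramethylcyclobutane-1,3-dione | CC1(C)C(=O)C(C)(C)C1=O | starting material
2 | ethyl acetate | CCOC(C)=O | starting material
3 | lithium enolate of ethyl acetate (lithium 1-ethoxyethenolate), not isolated | [Li+].[O-]C(=C)OCC | intermediate
4 | ethyl 2-(1-hydroxy-2,2,4,4-tetramethyl-3-oxocyclobutyl)acetate | CCOC(=O)CC1(O)C(C)(C)C(=O)C1(C)C | intermediate
5 | isobutyraldehyde (2-methylpropanal) | CC(C)C=O | starting material
6 | (1R,5R)-(+)-β-pinene, (1R,5R)-6,6-dimethyl-2-methylidenebicyclo[3.1.1]heptane | C=C1CC[C@@H]2C[C@H]1C2(C)C | starting material
7 | ethyl 4,4,6-trimethyl-3,5-dioxoheptanoate (present as its potassium enolate), not isolated | CCOC(=O)CC(=O)C(C)(C)C(=O)C(C)C | intermediate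
8 | syncarpic acid, 2,2,4,4-tetramethylcyclohexane-1,3,5-trione (formed as its potassium enolate, released by AcOH), not isolated | CC1(C)C(=O)CC(=O)C(C)(C)C1=O | intermediate
9 | isobutylidenesyncarpic acid, 2,2,4,4-tetramethyl-6-(2-methylpropylidene)cyclohexane-1,3,5-trione, not isolated | CC(C)C=C1C(=O)C(C)(C)C(=O)C(C)(C)C1=O | intermediate
10 | (1S,2S,4'S,5R)-6,6,6',6',8',8'-hexamethyl-4'-(propan-2-yl)-3',4'-dihydrospiro[bicyclo[3.1.1]heptane-2,2'-chromene]-5',7'(6'H,8'H)-dione; ring oxygen on the pinane face anti to the gem-dimethyl bridge, isopropyl cis to pinane C3 across the pyran ring | CC(C)[C@@H]1C[C@]2(CC[C@@H]3C[C@H]2C3(C)C)OC2=C1C(=O)C(C)(C)C(=O)C2(C)C | target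

**Step count and risk**

Total step count: 2. Longest linear sequence: 2 steps (1 → 4 → 10). The route has only two steps, so both are ranked.

First, step 2 (Proposed new method). What may go wrong:
- The anionic sequence may stall after ring opening, because the enolised β-keto ester resists C-acylation by the hindered tertiary enolate.
- Alkoxide and alcohols carried into the buffered second stage may slow the condensation.
- In the cycloaddition, weak exo/endo discrimination or competing ene transfer of the allylic hydrogen of the pinene would lower the amount of 10.

Fallback (known chemistry, stepwise with isolated intermediates and a stable heterodiene precursor): it sets out from 4 and returns to the route at 10. Compound 4 is opened with catalytic K2CO3 in EtOH at room temperature and 7 is isolated. 7 is closed by a conventional Dieckmann condensation (NaOEt, EtOH, reflux, acidic work-up) and 8 is isolated. 8 is condensed with 5 and one equivalent of piperidine (CH2Cl2, rt) to the Mannich base 2,2,4,4-tetramethyl-6-[2-methyl-1-(piperidin-1-yl)propyl]cyclohexane-1,3,5-trione F1. F1 is then heated with an excess of 6 (toluene, catalytic AcOH, 80 °C); retro-Mannich elimination should release 9 slowly, and 9 is trapped to give 10.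

Second, step 1. What may go wrong: the lithium alkoxide may open before the quench, a second enolate may add to the remaining ring ketone, or the ester enolate may self-condense. Material that has already opened to 7 would still be a competent substrate for step 2. Fallback (different enolate source, neutral conditions): it sets out from 1 and returns to the route at 4. A Reformatsky addition of the zinc enolate generated from ethyl bromoacetate and Zn dust (THF, 0 °C → rt, mild acidic work-up) should give 4 directly, since the covalent zinc alkoxide should not fragment; no new compound is formed on the way (F0).

**Further compounds**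

F1 | step 2 | 2,2,4,4-tetramethyl-6-[2-methyl-1-(piperidin-1-yl)propyl]cyclohexane-1,3,5-trione (racemic at the amino-bearing carbon) | CC(C)C(N1CCCCC1)C1C(=O)C(C)(C)C(=O)C(C)(C)C1=O
F0 | step 1 | none | none
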